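Between the noon and winter runs, both at 85 °C with first end groups and protic impurity unchanged, the common logarithm of the second end groups rose by 0.172 and that of the last links reading by 0.151, so I took n = 0.880, an apparent order that I called the yield order, the powers of ten of final links gained per power of ten of second end groups; it carries the scatter of the two readings behind it.

| flask | first end groups | second end groups | protic impurity | temperature | remark | time |
|---|---|---|---|---|---|---|
| noon | 0.30 M | 0.33 M | 0.030 M | 85 °C | run made earlier |  |
| dusk | 0.30 M | 0.22 M | 0.030 M | 96 °C | run made earlier |  |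
| winter | 0.30 M | 0.49 M | 0.030 M | 85 °C | run made earlier |  |
| midnight | 0.45 M | 0.33 M | 0.030 M | 96 °C | run made earlier |  |
| delta | 0.30 M | 0.330 M (in portions, 5, over 8.0 min) | 0.0300 M | 90 °C | first portion at the start, last at 8.0 min | 40 min |
| zeta | 0.30 M (fed, over 8.0 min) | 0.330 M | 0.0300 M |  | the addition at 60 °C, then warmed to 90 °C; the feed brings no volume worth counting | 40 min |
| alpha | 0.30 M | 0.330 M | 0.0300 M | 90 °C | everything together at the start | 40 min |
| epsilon | 0.30 M | 0.330 M | 0.0300 M |  | everything together at the start at 60 °C, warmed to 90 °C at 8.0 min | 40 min |
| eta | 0.30 M (fed, over 8.0 min) | 0.330 M | 0.0300 M | 90 °C | all else is in the flask from the start; the feed brings no volume worth counting | 40 min |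
| gamma | 0.30 M | 0.330 M (fed, over 50 s) | 0.0300 M | 90 °C | all else is in the flask from the start; the feed brings no volume worth counting | 40 min |

| run | time / min | links / % | first end groups / % |
|---|---|---|---|
| noon | 2.00 | 27.0 | 24.8 |
| noon | 4.00 | 21.6 | 8.6 |
| noon | 6.00 | 18.8 | 4.1 |
| noon | 12.0 | 18.0 | 0 |
| noon | 25.0 | 17.3 | 0 |
| dusk | 4.00 | 8.0 | 19.3 |
| dusk | 10.0 | 6.9 | 16.9 |
| dusk | 20.0 | 6.9 | 14.6 |
| dusk | 30.0 | 7.4 | 12.7 |
| dusk | 40.0 | 7.2 | 14.2 |
| winter | 3.00 | 33.7 | 7.5 |
| winter | 6.00 | 27.0 | 2.1 |
| winter | 12.0 | 24.9 | 1.7 |
| winter | 20.0 | 24.1 | 0 |
| winter | 40.0 | 24.5 | 0.3 |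
| midnight | 4.00 | 11.5 | 20.4 |
| midnight | 10.0 | 11.7 | 18.9 |
| midnight | 20.0 | 8.7 | 16.9 |
| midnight | 30.0 | 8.8 | 14.1 |
| midnight | 40.0 | 9.7 | 12.0 |

(scatter of a reading: 1 percentage point)

- a species is counted by the first end groups in it: one side product counts as two
- candidate steps: first end groups + protic impurity -> quenched substrate; first end groups + second end groups -> rings; first end groups + second end groups -> links; links <-> isomer of the product; first end groups + links -> side product

1. the flask that comes out highest in amount of links, in percent of the first end groups charged, or "all alike" when all lie within 1.5 percentage points (delta / zeta / alpha / epsilon / eta / gamma / all alike)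
2. links at the end, in percent of the first end groups charged, delta
3. links at the end, in percent of the first end groups charged, zeta
4. links at the end, in percent of the first end groups charged, alpha
5. links at the end, in percent of the first end groups charged, epsilon
6. links at the end, in percent of the first end groups charged, eta
7. links at the end, in percent of the first end groups charged, gamma

The first rung of my ladder was the loss of first end groups: in the noon run they fell from 24.8% to 8.6% between 2.00 min and 4.00 min, which reads as a half-life of 1.31 min. The next rung overlapped it, for noon links fell from 27.0% at 2.00 min to 18.0% at 12.0 min and then stood within the scatter, at 17.3% at 25.0 min, so a plateau followed the fall. The last rung was the creep in the midnight run, where second end groups were the limiting reagent at 0.33 M against 0.45 M of first end groups: first end groups went from 20.4% to 12.0%, which reads as a half-life of 47.0 min, and that lies 1.55 powers of ten above the first rung. Because that creep is so much slower, I expected a flask with enough second end groups to lay down its links in the first minutes and then sit on its plateau.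

I therefore applied n to delta, where the second end groups come in equal portions of 0.0660 M, and, assuming that one portion is the level the first end groups meet, extending n below the range of the two runs behind it and leaving aside the step to 90 °C, I reckoned from the noon plateau an estimate of 4.20% of links in delta.

The forecast put eta highest and gave delta 7% (3.5% to 12%), zeta 17%, alpha 16.5%, epsilon 17%, eta 17.5% and gamma 16%, saying “The 60 °C starts stay near batch, though extrapolation is uncertain.”; its delta lay above my figure.

The flasks gave delta 5.82%, zeta 21.5%, alpha 17.2%, epsilon 24.0%, eta 17.3% and gamma 13.3%, so epsilon came highest, 7 percentage points above the forecast's figure for it.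

    first end groups + protic impurity → quenched substrate (k = 0.0520 M⁻¹ s⁻¹, Ea = 57.0 kJ mol⁻¹)
    first end groups + second end groups → rings, rate k2*[first end groups] as long as [second end groups] is above zero (k = 0.00695 s⁻¹, Ea = 111 kJ mol⁻¹)
    first end groups + second end groups → links (k = 0.0420 M⁻¹ s⁻¹, Ea = 51.0 kJ mol⁻¹)
    links ⇌ isomer of the product (K = 1.70, k = 0.0108 s⁻¹, Ea = 110 kJ mol⁻¹, ΔH = −19.0 kJ mol⁻¹)
    first end groups + links → side product (k = 0.00226 M⁻¹ s⁻¹, Ea = 67.0 kJ mol⁻¹)
    (constants at 90 °C)

Epsilon had come to rest: at 40.0 min its first end groups stood at 0%, and at 400 min its links read 24.0%, as they did at the asked time. Delta likewise held 5.82% at 400 min. Read through n, delta's 5.82% against alpha's 17.2% stands for an estimated effective level of 0.0963 M of second end groups, beside the 0.0660 M of one portion. For the neighbour, delta with 1.3 M of second end groups, n gave 19.4% of links, and the computed flask gave 16.9%.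

(The data are simulated with constants of no real substance; noise was put on by code.)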